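**Retrosynthetic overview**

- The strategy rests on C2 of the dihydropyran ring (ring B): a quaternary carbon carrying CH3, O1 and two CH2 groups, C3 inside the ring and C1' of the side chain. This is a 2-methylglycidyl unit whose configuration can be bought.
- Key disconnections C3–C4 and C1'–C2': in one flask (S)-2-methylglycidyl tosylate is opened at its oxirane CH2 by (2,5-dimethoxy-3-methylbenzyl)magnesium chloride, the alkoxide moves the oxirane onto the former CH2OTs carbon, and the C15 Grignard reagent (C2'–C13') opens the new oxirane. The C2–O bond is never broken.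
- The chain reagent is cut at C5'–C6' (citronellyl Grignard reagent plus silyl-protected (S)-3-bromo-2-methylpropanol, copper catalysis) and at C2'–C3' (formaldehyde). C4' and C8' come from the chiral pool.
- Ring order: the benzene ring (ring A) is bought with 4-methoxy-2-methylphenol and receives its benzylic carbon C4 by ortho-formylation. Ring B is closed last at O1–C8a through the quinone and its cyclic 8a-methoxy ketal, and zinc then restores ring A.

Key step: step 13

Assumption: (R)-2-methylglycidol, (S)-3-bromo-2-methylpropan-1-ol (the bromo alcohol made from the Roche ester) and (R)-citronellyl bromide are bought in high enantiomeric purity; the enantiomeric purity of the glycidyl tosylate is checked before the key step and raised by recrystallisation if needed.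
Remark: the C4' unit is used as the silyl ether of the bromo alcohol and not as a β-sulfonyloxy ester, because such an ester eliminates to the methacrylate under Grignard conditions and would lose C4'.
Remark: the two Grignard reagents of the key step are prepared as titrated stock solutions in steps of their own, since the key step depends on their titre; the other two Grignard reagents are made and used in one flask.

**Route**

Step 1
Reactants: 1 4-methoxy-2-methylphenol
Product: 2 2-hydroxy-5-methoxy-3-methylbenzaldehyde
Conditions: MgCl2 (1.5 equiv), Et3N (3.8 equiv), (CH2O)n (7 equiv), MeCN, reflux; aq HCl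
Reagents that add atoms: paraformaldehyde (formaldehyde), C=O
Why: Casnati–Skattebøl ortho-formylation delivers formaldehyde from the magnesium phenoxide only to an ortho position, and C6 is the one free ortho carbon (C2 carries CH3, C4 carries OCH3), so the future C4 of the chroman is placed next to the future C8a oxygen without isomers.

Step 2
Reactants: 2 2-hydroxy-5-methoxy-3-methylbenzaldehyde
Product: 3 2,5-dimethoxy-3-methylbenzaldehyde
Conditions: MeI (1.5 equiv), K2CO3 (2 equiv), DMF, 25 °C
Reagents that add atoms: iodomethane, CI
Why: Williamson O-methylation of the phenol in DMF gives the hydroquinone dimethyl ether, which is inert to Grignard reagents and is unmasked later by oxidative demethylation.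

Step 3
Reactants: 3 2,5-dimethoxy-3-methylbenzaldehyde
Product: 4 (2,5-dimethoxy-3-methylphenyl)methanol
Conditions: NaBH4 (1.0 equiv), MeOH, 0 °C
Reagents that add atoms: none
Why: Hydride reduction of an aryl aldehyde by NaBH4 is clean and touches nothing else in the molecule.

Step 4
Reactants: 4 (2,5-dimethoxy-3-methylphenyl)methanol
Product: 5 1-(chloromethyl)-2,5-dimethoxy-3-methylbenzene
Conditions: SOCl2 (1.2 equiv), CH2Cl2, 0 → 20 °C; used without storage
Reagents that add atoms: thionyl chloride, O=S(Cl)Cl
Why: Deoxychlorination of an electron-rich benzylic alcohol through its chlorosulfite is fast at 0 °C, and the chloride is chosen over the bromide because it gives less Wurtz coupling in the next step.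

Step 5
Reactants: 5 1-(chloromethyl)-2,5-dimethoxy-3-methylbenzene
Product: 6 (2,5-dimethoxy-3-methylbenzyl)magnesium chloride (about 0.3 M in THF, titrated)
Conditions: Mg turnings (3 equiv, activated with i-Bu2AlH, 1 mol %), THF, 0 °C, slow addition of dilute 5; titration
Reagents that add atoms: magnesium, [Mg]
Why: Grignard formation by insertion of magnesium into a benzylic C–Cl bond is reliable when the halide is kept dilute over excess metal in the cold, which holds back Wurtz homocoupling, the only serious competitor.

Step 6
Reactants: 7 (R)-2-methylglycidol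
Product: 8 (S)-2-methylglycidyl tosylate
Conditions: TsCl (1.1 equiv), Et3N (1.5 equiv), DMAP (5 mol %), CH2Cl2, −10 → 0 °C
Reagents that add atoms: p-toluenesulfonyl chloride, Cc1ccc(cc1)S(=O)(=O)Cl
Why: O-Sulfonylation of the primary hydroxyl (tosylation) leaves every bond at C2 untouched, so the configuration of 7 is carried over and the descriptor changes from R to S only because CH2OTs outranks the ring CH2.

Step 7
Reactants: 9 (S)-3-bromo-2-methylpropan-1-ol
Product: 10 (S)-(3-bromo-2-methylpropoxy)(tert-butyl)dimethylsilane
Conditions: TBSCl (1.1 equiv), imidazole (1.5 equiv), CH2Cl2, 0 → 20 °C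
Reagents that add atoms: tert-butyldimethylsilyl chloride, CC(C)(C)[Si](C)(C)Cl
Why: Silylation of a primary alcohol with imidazole is routine and gives an ether that survives Grignard and copper reagents, while the stereocentre (the future C4') is not involved.

Step 8
Reactants: 11 (R)-citronellyl bromide; 10 (S)-(3-bromo-2-methylpropoxy)(tert-butyl)dimethylsilane
Product: 13 tert-butyldimethyl{[(2R,6S)-2,6,10-trimethylundec-9-en-1-yl]oxy}silane, via citronellylmagnesium bromide 12 (not isolated)
Conditions: 11 (1.2 equiv), Mg, THF, 40 °C; then added to 10, Li2CuCl4 (3 mol %), NMP (4 equiv), THF, 0 → 20 °C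
Reagents that add atoms: none
Why: Kochi-type copper-catalysed cross-coupling of a primary alkyl Grignard reagent with a primary alkyl bromide forms C5'–C6' between two CH2 groups, so the stereocentres brought in by 11 (C8') and by 10 (C4') are spectators and cannot epimerise.

Step 9
Reactants: 13 tert-butyldimethyl{[(2R,6S)-2,6,10-trimethylundec-9-en-1-yl]oxy}silane
Product: 14 (6S,10R)-11-bromo-2,6,10-trimethylundec-2-ene
Conditions: Ph3PBr2 (1.3 equiv), CH2Cl2, 0 → 20 °C
Reagents that add atoms: triphenylphosphine dibromide, BrP(Br)(c1ccccc1)(c1ccccc1)c1ccccc1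
Why: Direct conversion of a primary silyl ether into the bromide by the bromophosphonium reagent (Si–O cleavage to an alkoxyphosphonium ion, then SN2 by bromide, an Appel-type process) releases no HBr, so the trisubstituted alkene is left alone and the neighbouring stereocentre is untouched.

Step 10
Reactants: 14 (6S,10R)-11-bromo-2,6,10-trimethylundec-2-ene
Product: 16 (3R,7S)-3,7,11-trimethyldodec-10-en-1-ol, via trimethylundecenylmagnesium bromide 15 (not isolated)
Conditions: Mg, THF, 45 °C; then (CH2O)n (3 equiv, dried), THF, 0 → 50 °C; aq NH4Cl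
Reagents that add atoms: paraformaldehyde (formaldehyde), C=O
Why: Addition of a primary alkyl Grignard reagent to formaldehyde is the standard one-carbon homologation to a primary alcohol and supplies C2' without touching C4' or C8'.

Step 11
Reactants: 16 (3R,7S)-3,7,11-trimethyldodec-10-en-1-ol
Product: 17 (6S,10R)-12-bromo-2,6,10-trimethyldodec-2-ene
Conditions: CBr4 (1.2 equiv), PPh3 (1.3 equiv), CH2Cl2, 0 °C
Reagents that add atoms: carbon tetrabromide, BrC(Br)(Br)Br
Why: Appel bromination of an unhindered primary alcohol is neutral and fast, so the alkene and both stereocentres are unaffected.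

Step 12
Reactants: 17 (6S,10R)-12-bromo-2,6,10-trimethyldodec-2-ene
Product: 18 [(3R,7S)-3,7,11-trimethyldodec-10-en-1-yl]magnesium bromide (about 0.5 M in THF, titrated)
Conditions: Mg turnings (2 equiv, activated with i-Bu2AlH, 1 mol %), THF, 40 °C; titration
Reagents that add atoms: magnesium, [Mg]
Why: Grignard formation from an unbranched primary bromide is routine, and the trisubstituted alkene is too remote to trap the transient radical.

Step 13
Reactants: 8 (S)-2-methylglycidyl tosylate; 6 (2,5-dimethoxy-3-methylbenzyl)magnesium chloride; 18 [(3R,7S)-3,7,11-trimethyldodec-10-en-1-yl]magnesium bromide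
Product: 21 (3R,7R,11S)-1-(2,5-dimethoxy-3-methylphenyl)-3,7,11,15-tetramethylhexadec-14-en-3-ol, via chloromagnesium tosyloxy alkoxide 19 (not isolated), via arylethyl methyl oxirane 20 (not isolated)
Conditions: 8 (1.0 equiv), CuI (10 mol %), THF, −40 °C, 6 (0.97 equiv) added over 1 h; 25 °C, 2 h; then CuI (5 mol %), 18 (1.4 equiv), −30 → 20 °C; aq NH4Cl/NH3
Reagents that add atoms: none
Why: Under CuI catalysis 6 opens the oxirane of 8 at its CH2 by SN2 at −40 °C (forming C3–C4) to give the tertiary chloromagnesium alkoxide 19, which on warming displaces the neighbouring tosylate so that the same oxygen now bridges C2 and the former CH2OTs carbon (oxirane 20), and 18 then opens 20 at its CH2 (forming C1'–C2') under the same catalysis. The closest known reaction type is the copper-catalysed Grignard opening of glycidyl sulfonates and of epichlorohydrin followed by alkoxide ring closure (a Payne-type epoxide migration) and a second opening, that is, the use of these compounds as linchpins for two different carbanions. No ring of the target is closed; the only ring formed is the transient oxirane of 20, by 3-exo-tet displacement helped by the geminal substitution at C2. No stereocentre is created: all three substitutions take place at CH2 groups and the C2–O bond is never broken, so C2 keeps the configuration bought with 7, and the order of addition alone (benzyl to the ring CH2 = C3, chain to the former CH2OTs carbon = C1') translates it into 3R in 21. The step needs site selectivity for the oxirane CH2 over the tosylate CH2, which the neopentyl-like position of the tosylate secures since it reacts only intramolecularly, and it needs 6 to be used up before 19 closes, which the cold, slow addition of slightly less than one equivalent of 6 secures.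

Step 14
Reactants: 21 (3R,7R,11S)-1-(2,5-dimethoxy-3-methylphenyl)-3,7,11,15-tetramethylhexadec-14-en-3-ol
Product: 22 2-[(3R,7R,11S)-3-hydroxy-3,7,11,15-tetramethylhexadec-14-en-1-yl]-6-methyl-1,4-benzoquinone
Conditions: (NH4)2Ce(NO3)6 (2.5 equiv), MeCN/H2O (2:1), 0 °C, 15 min
Reagents that add atoms: water, O
Why: Oxidative demethylation of a hydroquinone dimethyl ether by the one-electron oxidant (NH4)2Ce(NO3)6 (ipso attack of water on the arene radical cation, loss of methanol) is fast at 0 °C, a contact too short and too cold to touch the tertiary alcohol or the isolated alkene, and it does not involve C2.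

Step 15
Reactants: 22 2-[(3R,7R,11S)-3-hydroxy-3,7,11,15-tetramethylhexadec-14-en-1-yl]-6-methyl-1,4-benzoquinone
Product: 23 (2R)-8a-methoxy-2,8-dimethyl-2-[(4R,8S)-4,8,12-trimethyltridec-11-en-1-yl]-3,4-dihydro-2H-chromen-6(8aH)-one (both C8a epimers)
Conditions: HC(OMe)3 (3 equiv), MeOH/CH2Cl2 (1:4), TsOH·H2O (5 mol %), 0 °C; Et3N quench
Reagents that add atoms: trimethyl orthoformate, COC(OC)OC
Why: In this acid-catalysed ketalisation the tertiary hydroxyl adds to the C8a carbonyl (6-exo-trig, forming O1–C8a and ring B) and the hemiketal is trapped as the mixed methyl ketal while the orthoformate removes water, so the C2–O bond stays intact and C2 keeps its R configuration, and the new centre C8a forms as both epimers, which is of no consequence because it becomes sp2 again in step 16.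

Step 16
Reactants: 23 (2R)-8a-methoxy-2,8-dimethyl-2-[(4R,8S)-4,8,12-trimethyltridec-11-en-1-yl]-3,4-dihydro-2H-chromen-6(8aH)-one
Product: 24 (2R)-2,8-dimethyl-2-[(4R,8S)-4,8,12-trimethyltridec-11-en-1-yl]-3,4-dihydro-2H-chromen-6-ol (CNP0221369.1)
Conditions: Zn dust (5 equiv), AcOH (10 equiv), THF, 0 → 20 °C, argon
Reagents that add atoms: none
Why: Two-electron reduction of a quinone monoketal with loss of one alkoxy group re-aromatises ring A to the p-alkoxyphenol, and the exocyclic methoxy group is the one lost because its departure gives the cyclic oxocarbenium ion stabilised by O1, so ring B and the configuration at C2 are kept while zinc in acetic acid does not reduce the alkene.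

**Compound list**

1 | 4-methoxy-2-methylphenol | COc1ccc(O)c(C)c1 | starting material
2 | 2-hydroxy-5-methoxy-3-methylbenzaldehyde | COc1cc(C)c(O)c(C=O)c1 | intermediate
3 | 2,5-dimethoxy-3-methylbenzaldehyde | COc1cc(C)c(OC)c(C=O)c1 | intermediate
4 | (2,5-dimethoxy-3-methylphenyl)methanol | COc1cc(C)c(OC)c(CO)c1 | intermediate
5 | 1-(chloromethyl)-2,5-dimethoxy-3-methylbenzene | COc1cc(C)c(OC)c(CCl)c1 | intermediate
6 | (2,5-dimethoxy-3-methylbenzyl)magnesium chloride | COc1cc(C)c(OC)c(C[Mg]Cl)c1 | intermediate
7 | (R)-2-methylglycidol | OC[C@]1(C)CO1 | starting material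
8 | (S)-2-methylglycidyl tosylate | Cc1ccc(cc1)S(=O)(=O)OC[C@]1(C)CO1 | intermediate
9 | (S)-3-bromo-2-methylpropan-1-ol | OC[C@H](C)CBr | starting material
10 | (S)-(3-bromo-2-methylpropoxy)(tert-butyl)dimethylsilane | CC(C)(C)[Si](C)(C)OC[C@H](C)CBr | intermediate
11 | (R)-citronellyl bromide, (R)-8-bromo-2,6-dimethyloct-2-ene | CC(C)=CCC[C@@H](C)CCBr | starting material
12 | (R)-citronellylmagnesium bromide | CC(C)=CCC[C@@H](C)CC[Mg]Br | intermediate
13 | tert-butyldimethyl{[(2R,6S)-2,6,10-trimethylundec-9-en-1-yl]oxy}silane | CC(C)=CCC[C@@H](C)CCC[C@@H](C)CO[Si](C)(C)C(C)(C)C | intermediate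
14 | (6S,10R)-11-bromo-2,6,10-trimethylundec-2-ene | CC(C)=CCC[C@@H](C)CCC[C@@H](C)CBr | intermediate
15 | [(2R,6S)-2,6,10-trimethylundec-9-en-1-yl]magnesium bromide | CC(C)=CCC[C@@H](C)CCC[C@@H](C)C[Mg]Br | intermediate
16 | (3R,7S)-3,7,11-trimethyldodec-10-en-1-ol | CC(C)=CCC[C@@H](C)CCC[C@@H](C)CCO | intermediate
17 | (6S,10R)-12-bromo-2,6,10-trimethyldodec-2-ene | CC(C)=CCC[C@@H](C)CCC[C@@H](C)CCBr | intermediate
18 | [(3R,7S)-3,7,11-trimethyldodec-10-en-1-yl]magnesium bromide | CC(C)=CCC[C@@H](C)CCC[C@@H](C)CC[Mg]Br | intermediate
19 | chloromagnesium (S)-4-(2,5-dimethoxy-3-methylphenyl)-2-methyl-1-(tosyloxy)butan-2-olate | Cc1ccc(cc1)S(=O)(=O)OC[C@](O[Mg]Cl)(C)CCc1cc(OC)cc(C)c1OC | intermediate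
20 | (S)-2-[2-(2,5-dimethoxy-3-methylphenyl)ethyl]-2-methyloxirane | C[C@]1(CCc2cc(OC)cc(C)c2OC)CO1 | intermediate
21 | (3R,7R,11S)-1-(2,5-dimethoxy-3-methylphenyl)-3,7,11,15-tetramethylhexadec-14-en-3-ol | CC(C)=CCC[C@@H](C)CCC[C@@H](C)CCC[C@](O)(C)CCc1cc(OC)cc(C)c1OC | intermediate
22 | 2-[(3R,7R,11S)-3-hydroxy-3,7,11,15-tetramethylhexadec-14-en-1-yl]-6-methyl-1,4-benzoquinone | CC(C)=CCC[C@@H](C)CCC[C@@H](C)CCC[C@](O)(C)CCC1=CC(=O)C=C(C)C1=O | intermediate
23 | (2R)-8a-methoxy-2,8-dimethyl-2-[(4R,8S)-4,8,12-trimethyltridec-11-en-1-yl]-3,4-dihydro-2H-chromen-6(8aH)-one, both C8a epimers | CC(C)=CCC[C@@H](C)CCC[C@@H](C)CCC[C@]1(C)CCC2=CC(=O)C=C(C)C2(OC)O1 | intermediate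
24 | (2R)-2,8-dimethyl-2-[(4R,8S)-4,8,12-trimethyltridec-11-en-1-yl]-3,4-dihydro-2H-chromen-6-ol | CC(C)=CCC[C@@H](C)CCC[C@@H](C)CCC[C@]1(C)CCc2cc(O)cc(C)c2O1 | target

**Step count and risks**

Total: 16 steps. Longest linear sequence: 10 steps (steps 7 to 16, from (S)-3-bromo-2-methylpropan-1-ol).

Three steps most likely to fail:

1. Step 13.
 - What may go wrong: the magnesium alkoxide may close while benzylic reagent is still present, so that the benzylic reagent also opens the second oxirane.
 - The alkoxide may instead close too slowly as its magnesium salt, so that the chain reagent finds no oxirane.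
 - Chloride from the Schlenk equilibrium may open the oxirane reversibly, or the benzylic reagent may displace the tosylate directly; either exchanges the two arms and erodes the configuration at C2.
 - Fallback, setting out from 7 and 6 and coming back at 20 and then 21: alcohol 7 is deprotonated with i-PrMgCl (1.0 equiv, THF, −30 °C) and its oxirane is opened by 6 (1.2 equiv, CuI 10 mol %, −30 → 0 °C) to give (S)-4-(2,5-dimethoxy-3-methylphenyl)-2-methylbutane-1,2-diol F1. The primary hydroxyl is tosylated selectively (TsCl, pyridine, 0 °C) to (S)-4-(2,5-dimethoxy-3-methylphenyl)-2-hydroxy-2-methylbutyl 4-methylbenzenesulfonate F2. K2CO3 in MeOH closes F2 to oxirane 20, which is isolated and opened in a separate flask by 18 (1.3 equiv, CuI 10 mol %, THF, −30 → 0 °C) to give 21.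
 - No leaving group is present during the first C–C bond formation, so the arms cannot exchange and a second benzylation is excluded, at the price of three more operations.

2. Step 15.
 - What may go wrong: ketalisation at the unhindered C6 carbonyl may compete with closure at the flanked C8a carbonyl, and methanol may add in conjugate fashion to the unsubstituted C5 and C7 positions of the quinone.
 - Fallback, setting out from 21 and coming back at 23: anodic oxidation of 21 (Pt anode, KOH 1 % in MeOH, 0 °C, undivided cell) should give the quinone bisketal (3R,7R,11S)-3,7,11,15-tetramethyl-1-(3,3,6,6-tetramethoxy-5-methylcyclohexa-1,4-dien-1-yl)hexadec-14-en-3-ol F3 without passing through the quinone.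
 - Dilute acid (AcOH, aqueous acetone, 0 °C) should hydrolyse only the ketal at C6, whose ionisation is helped by the alkyl groups at C4a and C8, to give 3-[(3R,7R,11S)-3-hydroxy-3,7,11,15-tetramethylhexadec-14-en-1-yl]-4,4-dimethoxy-5-methylcyclohexa-2,5-dien-1-one F4.
 - PPTS with molecular sieves in CH2Cl2 then exchanges one of the two C8a methoxy groups for the tertiary hydroxyl and gives 23.

3. Step 5.
 - What may go wrong: Wurtz homocoupling of the electron-rich benzylic chloride on the magnesium surface, leaving a weak solution of uncertain titre on which step 13 depends.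
 - Fallback, setting out from 5 and coming back at 6: Bu3SnLi (THF, −78 °C) displaces chloride to give tributyl[(2,5-dimethoxy-3-methylphenyl)methyl]stannane F5, which can be purified.
 - Tin–lithium exchange with MeLi (1.0 equiv, THF, −78 °C) gives (2,5-dimethoxy-3-methylbenzyl)lithium F6 beside inert Bu3SnMe, and anhydrous MgCl2 (1.05 equiv) converts it into 6.
 - Carbanion and benzylic halide never meet, so homocoupling is excluded.

**Further compounds**

F1 | step 13 | (S)-4-(2,5-dimethoxy-3-methylphenyl)-2-methylbutane-1,2-diol | OC[C@](O)(C)CCc1cc(OC)cc(C)c1OC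
F2 | step 13 | (S)-4-(2,5-dimethoxy-3-methylphenyl)-2-hydroxy-2-methylbutyl 4-methylbenzenesulfonate | Cc1ccc(cc1)S(=O)(=O)OC[C@](O)(C)CCc1cc(OC)cc(C)c1OC
F3 | step 15 | (3R,7R,11S)-3,7,11,15-tetramethyl-1-(3,3,6,6-tetramethoxy-5-methylcyclohexa-1,4-dien-1-yl)hexadec-14-en-3-ol | CC(C)=CCC[C@@H](C)CCC[C@@H](C)CCC[C@](O)(C)CCC1=CC(OC)(OC)C=C(C)C1(OC)OC
F4 | step 15 | 3-[(3R,7R,11S)-3-hydroxy-3,7,11,15-tetramethylhexadec-14-en-1-yl]-4,4-dimethoxy-5-methylcyclohexa-2,5-dien-1-one | CC(C)=CCC[C@@H](C)CCC[C@@H](C)CCC[C@](O)(C)CCC1=CC(=O)C=C(C)C1(OC)OC
F5 | step 5 | tributyl[(2,5-dimethoxy-3-methylphenyl)methyl]stannane | CCCC[Sn](CCCC)(CCCC)Cc1cc(OC)cc(C)c1OC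
F6 | step 5 | (2,5-dimethoxy-3-methylbenzyl)lithium | [Li]Cc1cc(OC)cc(C)c1OC
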